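The numbers in the tables are calculated for substances that don't exist, and the scatter is random.

Slowness sets in early in the south run, which is this very flask followed so far: from 3.00 h to 4.00 h the substrate reading holds at 31.8%, with 68.2% of the substrate gone.

common to all: substrate 0.033 M; partner 0.0314 M

| flask | remark | time |
|---|---|---|
| south | the very flask that is asked about, followed so far |  |
| flask |  | 30 h |

south run (percent of the substrate charged)

| time / h | target / % | substrate / % |
|---|---|---|
| 0.667 | 24.0 | 49.6 |
| 1.33 | 29.3 | 38.6 |
| 2.00 | 30.9 | 35.5 |
| 2.50 | 31.7 | 32.7 |
| 3.00 | 31.7 | 31.8 |
| 4.00 | 32.1 | 31.8 |

(scatter of a reading: 0.5 percentage points)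

1. the best time, 30 h at the latest, for target
2. the amount of target, in percent of the substrate charged, at that time
3. the first time at which target reaches 23%, in the same percent

- a reading or a percentage of target counts all its forms, free or not

The quantity to carry is the selectivity, the share of target in the substrate gone, 0.471 at the last reading and 0.476 at the first, so close to the even split of 0.5 at both readings. My own reckoning takes the best as this share of the substrate gone on the plateau, about 32.1%, reached from about 3.00 h on. The level of 23% then needs 48.8% of the substrate gone, a little less than the 50.4% gone at the first reading, so by this reckoning it falls just before 0.667 h.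

The forecast, holding that “the plateau looks real”, gives 32.3% at 6 h and 0.6 h for the level; the flask gives 32.3% at 4.07 h and 0.609 h.

    substrate + target → side product (k = 0.0740 /M/min)
    partner → decomposed reagent (k = 0.00730 /min)
    substrate + partner → second isomer (k = 0.170 /M/min)
    crystals ⇌ target, rate k4*(cs4 - [target]) while solid is left; crystals form when [target] > cs4 (solubility = 1.50 mM, k = 0.190 /min)
    substrate + partner → isomer of the product (k = 0.310 /M/min)
    substrate + partner → target (k = 0.470 /M/min)

At that best time the flask has substrate at 30.9%, and the share, applied to the substrate gone, gives 32.5% of target. At the start the step to target uses substrate 1.5 times as fast as the step to isomer of the product, and of the substrate used by the three steps with partner, a share of 0.495 goes to target.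

A neighbour flask, charged with 0.13 M of partner, ends with substrate at 0%, so the share gives 47.1% of target; the computed amount is 49.1%.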